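**Overview**

- Retrosynthesis: with the quinone numbered C1(=O), C2(OH), C3(CH3), C4(=O), C5(OH), C6(pentadecyl), the two hydroxyls are first masked as methyl ethers; the ring is then cut at C3–C4 (the key bond), at C1–C2, and at the bond from C6 to the side chain.
- Enabling feature: each ring C=C of the benzoquinone carries one oxygen and one carbon substituent, with the oxygens para (C2, C5). C4(=O)–C5(O)=C6(alkyl)–C1(=O) is therefore the four-carbon ring of a squarate, and C2(O)=C3–CH3 is C1, C2 and C3 of 1-methoxyallene.
- Forward: lithiated methoxyallene and then pentadecyllithium are added to the intact four-membered ring of dimethyl squarate. A 1,3-carbonyl transposition puts the carbinol next to the alkyl-bearing carbon. The six-membered ring, the only ring of the target, then forms in one thermal ring expansion, and hydrolysis of the two vinylogous esters ends the route.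
- Stereochemistry: the target is achiral; the carbinol centres of the intermediates are racemic or mixed and all are erased in the ring expansion.

Key step: step 7

Assumption: the target has no stereocentre and no stereogenic double bond, so the request for a single enantiomer is met by the compound itself. All 4-allenylcyclobutenones (4, 5, 11, 12) are kept at or below room temperature until step 7, because they are the substrates of the thermal ring opening.

**Route**

Step 1
Reactants: 1 methoxyallene; 2 dimethyl squarate
Product: 4 rac-4-hydroxy-2,3-dimethoxy-4-(1-methoxypropa-1,2-dien-1-yl)cyclobut-2-en-1-one, via 1-lithio-1-methoxyallene 3 (not isolated)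
Conditions: 1, n-BuLi, THF, −78 °C; cannulate into 2, THF, −78 °C; aq. NH4Cl at −78 °C
Reagents that add atoms: none
Why: n-BuLi removes the acidic hydrogen on the oxygen-bearing allene carbon, and the allenyllithium adds through that carbon to one of the two equivalent squarate carbonyls (1,2-addition of an organolithium to a squaric ester), the remaining carbonyl being a much less electrophilic vinylogous ester so that mono-addition stops there; the new carbinol centre forms racemic, which is immaterial because it is destroyed in step 7.

Step 2
Reactants: 4 rac-4-hydroxy-2,3-dimethoxy-4-(1-methoxypropa-1,2-dien-1-yl)cyclobut-2-en-1-one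
Product: 5 rac-2,3-dimethoxy-4-(1-methoxypropa-1,2-dien-1-yl)-4-(trimethylsilyloxy)cyclobut-2-en-1-one
Conditions: TMSCl, Et3N, DMAP (cat.), CH2Cl2, 0 °C
Reagents that add atoms: chlorotrimethylsilane, C[Si](C)(C)Cl
Why: O-silylation of a tertiary alcohol with a silyl chloride and amine base caps the first carbinol so that only the second one can later be acylated and ionised, while the excess amine keeps HCl away from the acid-labile allenyl ether.

Step 3
Reactants: 6 1-bromopentadecane
Product: 7 1-iodopentadecane
Conditions: NaI, acetone, reflux
Reagents that add atoms: sodium iodide, [Na+].[I-]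
Why: Finkelstein halide exchange (SN2), driven by precipitation of sodium bromide, gives the primary iodide needed for clean lithium–halogen exchange.

Step 4
Reactants: 7 1-iodopentadecane; 5 rac-2,3-dimethoxy-4-(1-methoxypropa-1,2-dien-1-yl)-4-(trimethylsilyloxy)cyclobut-2-en-1-one
Product: 9 2,3-dimethoxy-4-(1-methoxypropa-1,2-dien-1-yl)-1-pentadecyl-4-(trimethylsilyloxy)cyclobut-2-en-1-ol (racemic mixture of diastereomers), via pentadecyllithium 8 (not isolated)
Conditions: 7, t-BuLi (2.1 equiv), pentane–Et2O 3:2, −78 °C, then rt 1 h; add to 5, THF, −78 °C; aq. NH4Cl at −78 °C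
Reagents that add atoms: none
Why: lithium–iodine exchange of a primary iodide with two equivalents of t-BuLi is fast and irreversible, and the primary alkyllithium should then add 1,2 to the only carbonyl of 5 (organolithium addition to the vinylogous ester carbonyl of an O-protected squarate mono-adduct) faster than it metalates the allene terminus; the new carbinol centre forms as a diastereomer mixture, which does not matter because this carbon becomes sp2 in step 5.

Step 5
Reactants: 9 2,3-dimethoxy-4-(1-methoxypropa-1,2-dien-1-yl)-1-pentadecyl-4-(trimethylsilyloxy)cyclobut-2-en-1-ol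
Product: 11 rac-2-methoxy-4-(1-methoxypropa-1,2-dien-1-yl)-3-pentadecyl-4-(trimethylsilyloxy)cyclobut-2-en-1-one, via tertiary trifluoroacetate 10 (not isolated)
Conditions: (CF3CO)2O, pyridine, CH2Cl2, −78 to 0 °C; then aq. NaHCO3
Reagents that add atoms: water, O
Why: trifluoroacetylation turns the tertiary allylic carbinol into a leaving group, ionisation gives a cyclobutenyl cation that is the oxocarbenium ion of the methoxy group at the far end of the allyl system, and water from the bicarbonate quench adds there and expels methanol, a 1,3-carbonyl transposition of the Stork–Danheiser type; the silylated allenyl carbinol cannot ionise and pyridine keeps the medium near neutral for the allenyl ether.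

Step 6
Reactants: 11 rac-2-methoxy-4-(1-methoxypropa-1,2-dien-1-yl)-3-pentadecyl-4-(trimethylsilyloxy)cyclobut-2-en-1-one
Product: 12 rac-4-hydroxy-2-methoxy-4-(1-methoxypropa-1,2-dien-1-yl)-3-pentadecylcyclobut-2-en-1-one
Conditions: TBAF, AcOH (1:1), THF, −20 to 0 °C; concentrate cold and use at once
Reagents that add atoms: none
Why: fluoride cleavage of a trimethylsilyl ether, buffered with acetic acid so that no free alkoxide can add to the allene or open the strained ring, frees the hydroxyl whose proton is needed in step 7.

Step 7
Reactants: 12 rac-4-hydroxy-2-methoxy-4-(1-methoxypropa-1,2-dien-1-yl)-3-pentadecylcyclobut-2-en-1-one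
Product: 15 2,5-dimethoxy-3-methyl-6-pentadecylcyclohexa-2,5-diene-1,4-dione, via dienylketene 13 (not isolated), via ortho-quinone methide 14 (not isolated)
Conditions: PhMe (0.01 M), 90 °C, Ar
Reagents that add atoms: none
Why: Heating opens the cyclobutenone by conrotatory 4π-electrocyclic cleavage of its C1–C4 bond to dienylketene 13, whose ketene carbon then bonds to the central allene carbon in a thermal 6π-electrocyclisation that closes the only ring of the target, the six-membered carbocycle, as ortho-quinone methide 14. A proton shift from the ring hydroxyl to the exocyclic methylene (dienol to enone tautomerisation, relayed between molecules) should then give quinone 15 at the correct oxidation level without an oxidant, the allene terminus ending as the ring methyl group. The closest known reaction type is the thermal ring expansion of 4-allenyl-4-hydroxycyclobutenones through dienylketenes to ortho-quinone methides. No stereocentre is created and the racemic carbinol centre of 12 is erased. The step needs inward rotation of the allenyl group, which is secured by the strong preference of the hydroxyl donor on the same carbon for outward rotation, and it needs the 2,5-dioxygen pattern, which is already fixed in 12 because its carbinol carbon adjoins the pentadecyl-bearing carbon. High dilution keeps 14 from dimerising before it tautomerises.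

Step 8
Reactants: 15 2,5-dimethoxy-3-methyl-6-pentadecylcyclohexa-2,5-diene-1,4-dione
Product: 16 2,5-dihydroxy-3-methyl-6-pentadecylcyclohexa-2,5-diene-1,4-dione
Conditions: 2 M aq. NaOH, EtOH, 60 °C, Ar; then 2 M HCl, 0 °C
Reagents that add atoms: sodium hydroxide (aqueous), [Na+].[OH-]
Why: both methoxy groups are vinylogous methyl esters of the quinone carbonyls, so hydroxide replaces each by addition–elimination at the ring carbon (alkaline hydrolysis of methoxyquinones) to give the stable dianion of the dihydroxyquinone, and acidification releases the achiral target.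

**Compound list**

1 | methoxyallene (1-methoxypropa-1,2-diene) | COC=C=C | starting material
2 | dimethyl squarate (3,4-dimethoxycyclobut-3-ene-1,2-dione) | COC1=C(OC)C(=O)C1=O | starting material
3 | 1-lithio-1-methoxyallene | [Li]C(OC)=C=C | intermediate
4 | rac-4-hydroxy-2,3-dimethoxy-4-(1-methoxypropa-1,2-dien-1-yl)cyclobut-2-en-1-one | COC1=C(OC)C(O)(C(OC)=C=C)C1=O | intermediate
5 | rac-2,3-dimethoxy-4-(1-methoxypropa-1,2-dien-1-yl)-4-(trimethylsilyloxy)cyclobut-2-en-1-one | COC1=C(OC)C(O[Si](C)(C)C)(C(OC)=C=C)C1=O | intermediate
6 | 1-bromopentadecane | CCCCCCCCCCCCCCCBr | starting material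
7 | 1-iodopentadecane | CCCCCCCCCCCCCCCI | intermediate
8 | pentadecyllithium | [Li]CCCCCCCCCCCCCCC | intermediate
9 | 2,3-dimethoxy-4-(1-methoxypropa-1,2-dien-1-yl)-1-pentadecyl-4-(trimethylsilyloxy)cyclobut-2-en-1-ol (racemic, both diastereomers) | COC1=C(OC)C(O[Si](C)(C)C)(C(OC)=C=C)C1(O)CCCCCCCCCCCCCCC | intermediate
10 | 2,3-dimethoxy-4-(1-methoxypropa-1,2-dien-1-yl)-1-pentadecyl-4-(trimethylsilyloxy)cyclobut-2-en-1-yl trifluoroacetate (racemic, both diastereomers) | COC1=C(OC)C(O[Si](C)(C)C)(C(OC)=C=C)C1(OC(=O)C(F)(F)F)CCCCCCCCCCCCCCC | intermediate
11 | rac-2-methoxy-4-(1-methoxypropa-1,2-dien-1-yl)-3-pentadecyl-4-(trimethylsilyloxy)cyclobut-2-en-1-one | O=C1C(OC)=C(CCCCCCCCCCCCCCC)C1(O[Si](C)(C)C)C(OC)=C=C | intermediate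
12 | rac-4-hydroxy-2-methoxy-4-(1-methoxypropa-1,2-dien-1-yl)-3-pentadecylcyclobut-2-en-1-one | O=C1C(OC)=C(CCCCCCCCCCCCCCC)C1(O)C(OC)=C=C | intermediate
13 | (3E)-4-hydroxy-2,5-dimethoxy-3-pentadecylhepta-1,3,5,6-tetraen-1-one (dienylketene, allenyl group cis to the ketene carbon) | O=C=C(OC)/C(CCCCCCCCCCCCCCC)=C(/O)C(OC)=C=C | intermediate
14 | 4-hydroxy-2,5-dimethoxy-6-methylidene-3-pentadecylcyclohexa-2,4-dien-1-one (ortho-quinone methide) | O=C1C(OC)=C(CCCCCCCCCCCCCCC)C(O)=C(OC)C1=C | intermediate
15 | 2,5-dimethoxy-3-methyl-6-pentadecylcyclohexa-2,5-diene-1,4-dione | COC1=C(CCCCCCCCCCCCCCC)C(=O)C(OC)=C(C)C1=O | intermediate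
16 | 2,5-dihydroxy-3-methyl-6-pentadecylcyclohexa-2,5-diene-1,4-dione | CCCCCCCCCCCCCCCC1=C(O)C(=O)C(C)=C(O)C1=O | target

**Step count**

Total: 8 steps. Longest linear sequence: 7 steps (steps 1, 2, 4, 5, 6, 7, 8, from methoxyallene and dimethyl squarate); the side-chain arm (step 3) joins at step 4.

**Steps most likely to fail**

1. Step 7. The transient ortho-quinone methide may be lost to dimerisation, or to conjugate addition of the hydroxyl of a second molecule, before the intermolecular proton shift delivers the quinone. The fallback separates ring formation from the proton shift. It sets out from silyl ether 11, which is heated in dilute toluene; the same electrocyclic sequence should give the silyl-capped, fully substituted and therefore longer-lived 2,5-dimethoxy-6-methylidene-3-pentadecyl-4-(trimethylsilyloxy)cyclohexa-2,4-dien-1-one F1. The cooled solution is then treated with TBAF and acetic acid in THF at −78 °C. Desilylation in the presence of a proton source should release the dienolate, which is protonated to the conjugated quinone, so the sequence comes back to the route at 15.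

2. Step 5. The acylating and ionising medium may hydrolyse the allenyl enol ether or strip the silyl ether, or the cation may collapse unproductively instead of giving the transposed ketone. The fallback avoids any carbinol and any acid by substituting directly at the β-carbon of the vinylogous ester. It sets out from 5, which is treated with lithium benzenethiolate in THF at 0 °C. Thiolate addition–elimination at the methoxy-bearing β-carbon should give 2-methoxy-4-(1-methoxypropa-1,2-dien-1-yl)-3-(phenylsulfanyl)-4-(trimethylsilyloxy)cyclobut-2-en-1-one F2. Pentadecyllithium 8 and CuI in Et2O at −40 °C give the Gilman reagent lithium dipentadecylcuprate F3. Its addition–elimination on the β-arylthio enone F2 at −78 °C should replace the sulfur by the pentadecyl group and come back to the route at 11.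

3. Step 4. The basic alkyllithium may metalate the allene terminus, or add too slowly to the hindered carbonyl next to the quaternary silyloxy carbon, with the C15 reagent poorly soluble at −78 °C. The fallback reverses the order of the two additions, so that the alkyllithium meets only the unhindered squarate and the small allenyllithium makes the second bond. It sets out from 2 and 8, which at −78 °C should give 4-hydroxy-2,3-dimethoxy-4-pentadecylcyclobut-2-en-1-one F4. Silylation as in step 2 gives 2,3-dimethoxy-4-pentadecyl-4-(trimethylsilyloxy)cyclobut-2-en-1-one F5. Addition of allenyllithium 3 and quenching of the alkoxide in the flask with chlorotriethylsilane in THF/DMPU gives the mixed bis-silyl ether triethyl{[2,3-dimethoxy-1-(1-methoxypropa-1,2-dien-1-yl)-4-pentadecyl-4-(trimethylsilyloxy)cyclobut-2-en-1-yl]oxy}silane F6. K2CO3 in methanol at 0 °C removes only the trimethylsilyl group, to give 2,3-dimethoxy-4-(1-methoxypropa-1,2-dien-1-yl)-1-pentadecyl-4-(triethylsilyloxy)cyclobut-2-en-1-ol F7. The transposition of step 5 then gives 2-methoxy-4-(1-methoxypropa-1,2-dien-1-yl)-3-pentadecyl-4-(triethylsilyloxy)cyclobut-2-en-1-one F8. Buffered fluoride as in step 6 comes back to the route at 12.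

**Further compounds**

F1 | step 7 | 2,5-dimethoxy-6-methylidene-3-pentadecyl-4-(trimethylsilyloxy)cyclohexa-2,4-dien-1-one | O=C1C(OC)=C(CCCCCCCCCCCCCCC)C(O[Si](C)(C)C)=C(OC)C1=C
F2 | step 5 | 2-methoxy-4-(1-methoxypropa-1,2-dien-1-yl)-3-(phenylsulfanyl)-4-(trimethylsilyloxy)cyclobut-2-en-1-one | O=C1C(OC)=C(Sc2ccccc2)C1(O[Si](C)(C)C)C(OC)=C=C
F3 | step 5 | lithium dipentadecylcuprate | [Li+].CCCCCCCCCCCCCCC[Cu-]CCCCCCCCCCCCCCC
F4 | step 4 | 4-hydroxy-2,3-dimethoxy-4-pentadecylcyclobut-2-en-1-one | COC1=C(OC)C(O)(CCCCCCCCCCCCCCC)C1=O
F5 | step 4 | 2,3-dimethoxy-4-pentadecyl-4-(trimethylsilyloxy)cyclobut-2-en-1-one | COC1=C(OC)C(O[Si](C)(C)C)(CCCCCCCCCCCCCCC)C1=O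
F6 | step 4 | triethyl{[2,3-dimethoxy-1-(1-methoxypropa-1,2-dien-1-yl)-4-pentadecyl-4-(trimethylsilyloxy)cyclobut-2-en-1-yl]oxy}silane | COC1=C(OC)C(O[Si](C)(C)C)(CCCCCCCCCCCCCCC)C1(O[Si](CC)(CC)CC)C(OC)=C=C
F7 | step 4 | 2,3-dimethoxy-4-(1-methoxypropa-1,2-dien-1-yl)-1-pentadecyl-4-(triethylsilyloxy)cyclobut-2-en-1-ol | COC1=C(OC)C(O)(CCCCCCCCCCCCCCC)C1(O[Si](CC)(CC)CC)C(OC)=C=C
F8 | step 4 | 2-methoxy-4-(1-methoxypropa-1,2-dien-1-yl)-3-pentadecyl-4-(triethylsilyloxy)cyclobut-2-en-1-one | O=C1C(OC)=C(CCCCCCCCCCCCCCC)C1(O[Si](CC)(CC)CC)C(OC)=C=C
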